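## Retrosynthetic overview

1. Target ⇒ carvone-type enone 9. The C–Cl bond (cyclohexane C-3) comes from an equatorial alcohol by substitution with inversion, and the C–Br bond (C-4) from axial bromination of an enol ether.
2. Enone 9 ⇒ enal 4 + tert-butyl 3-oxopentanoate 5 by a one-pot amine-catalysed Michael addition/aldol condensation/decarboxylation ([3+3]) that forms the cyclohexane bonds C-1–C-2 and C-4–C-5. Enal 4 supplies C-1, C-6 and C-5; ketoester 5 supplies C-2, C-3, C-4 and the C-4 methyl.
3. Enal 4 ⇒ cross-metathesis of vinyl oxane 2 ⇒ bromoetherification of (S)-linalool 1. This is the chiral pool element: the linalool carbinol carbon becomes oxane C-2 and its vinyl CH becomes cyclohexane C-1.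
4. Ring order: oxane ring first (step 1), cyclohexane ring second (step 3).
5. Enabling feature: in the cyclohexane ring the CHCl carbon (C-3) lies 1,3 to the ring CH that carries the oxane (C-1) and next to the methyl-bearing CBr carbon (C-4). Read as a ketone at C-3, this is a 2-methyl-5-substituted cyclohexanone: C-2 and C-4 are the two nucleophilic α-carbons of a three-carbon ketone unit, and C-1 and C-5 are the electrophilic ends of a three-carbon enal unit.

Key step: step 3

Assumption: (S)-(+)-linalool (coriandrol) of high enantiomeric purity and tert-butyl 3-oxopentanoate are taken as catalogue compounds; the configuration of the linalool carbinol carbon is carried unchanged into oxane C-2.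

## Route

Step 1
Reactants: 1 (S)-(+)-linalool
Product: 2 (3R,6S)-3-bromo-6-ethenyl-2,2,6-trimethyloxane
Conditions: TBCO (1.1 equiv), CH2Cl2, −20 °C to rt, dark; chromatography
Reagents that add atoms: 2,4,4,6-tetrabromocyclohexa-2,5-dien-1-one (TBCO), O=C1C(Br)=CC(Br)(Br)C=C1Br
Why: Bromoetherification (6-endo-trig Markovnikov opening of the bromonium ion of the electron-rich trisubstituted alkene by the tertiary hydroxyl, the vinyl group not competing) should close the oxane through a chair transition state with bromine equatorial; because methyl and vinyl on the carbinol carbon are similar in size, the C-3 epimer and tetrahydrofuran regioisomers are expected alongside and are removed by chromatography, the (3R,6S) isomer (Br trans to vinyl) being carried on.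

Step 2
Reactants: 2 (3R,6S)-3-bromo-6-ethenyl-2,2,6-trimethyloxane; 3 (E)-but-2-enal (crotonaldehyde)
Product: 4 (E)-3-[(2S,5R)-5-bromo-2,6,6-trimethyloxan-2-yl]prop-2-enal
Conditions: 3 (5 equiv), second-generation Hoveyda–Grubbs catalyst RuCl2(H2IMes)(=CH-C6H4-2-O-i-Pr) (5 mol %), CH2Cl2, 40 °C
Reagents that add atoms: none
Why: Olefin cross-metathesis, in which the vinyl group on a fully substituted carbon cannot homodimerise and so should couple selectively with the electron-poor partner to the thermodynamically favoured (E)-enal, the alkyl bromide and the ether being inert to the ruthenium carbene.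

Step 3
Reactants: 4 (E)-3-[(2S,5R)-5-bromo-2,6,6-trimethyloxan-2-yl]prop-2-enal; 5 tert-butyl 3-oxopentanoate
Product: 9 (5S)-5-[(2S,5R)-5-bromo-2,6,6-trimethyloxan-2-yl]-2-methylcyclohex-2-en-1-one, via Michael adduct 6 (not isolated), via cyclohexenone ester 7 (not isolated), via keto acid 8 (not isolated)
Conditions: (R)-2-[diphenyl(trimethylsilyloxy)methyl]pyrrolidine (20 mol %), PhCO2H (20 mol %), toluene, rt; then TsOH·H2O (20 mol %), 80 °C
Reagents that add atoms: none
Why: The (R)-configured amine converts enal 4 into an (E)-iminium ion that is attacked at C-β by the enol of 5 (Michael addition, cyclohexane bond C-1–C-2), and after the acid is added the ethyl ketone of the released keto aldehyde 6 enolises toward its CH2 group, which adds to the aldehyde carbon (bond C-4–C-5) and dehydrates to 7, whose tert-butyl ester is cleaved to keto acid 8 that loses CO2. The closest known reaction type is the diarylprolinol silyl ether-catalysed one-pot Michael addition/aldol condensation/decarboxylation of tert-butyl β-ketoesters with enals to 5-substituted cyclohex-2-enones. The six-membered ring closes by a 6-(enolendo)-exo-trig aldol addition, and no other ring size competes because every other enol/carbonyl pairing in 6 would give a four-membered ring. The only new stereocenter that survives, cyclohexane C-1, is set by the catalyst, whose diphenyl(trimethylsilyloxy)methyl group shields the Si face of C-β in the s-trans (E)-iminium ion so that 5 adds to the Re face and gives the (S) configuration, while the ester-bearing carbon is cleared by decarboxylation. The step needs conjugate over direct addition and catalyst over substrate control: iminium activation secures the first (helped by the electron-withdrawing ring oxygen on the neighbouring fully substituted carbon, which offsets part of its steric shielding), and the second rests on that neighbouring stereocenter carrying two groups of similar size (methyl and ring CH2), so that its own facial bias should be small.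

Step 4
Reactants: 9 (5S)-5-[(2S,5R)-5-bromo-2,6,6-trimethyloxan-2-yl]-2-methylcyclohex-2-en-1-one
Product: 10 triethyl({(5S)-5-[(2S,5R)-5-bromo-2,6,6-trimethyloxan-2-yl]-2-methylcyclohex-1-en-1-yl}oxy)silane
Conditions: Et3SiH (1.5 equiv), RhCl(PPh3)3 (2 mol %), benzene, 60 °C
Reagents that add atoms: triethylsilane, CC[SiH](CC)CC
Why: Rhodium-catalysed 1,4-hydrosilylation of an enone with a monohydrosilane should deliver hydrogen to the β-carbon and silicon to oxygen, giving the tetrasubstituted silyl enol ether regiospecifically under neutral conditions that leave the secondary bromide untouched, with no new stereocenter.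

Step 5
Reactants: 10 triethyl({(5S)-5-[(2S,5R)-5-bromo-2,6,6-trimethyloxan-2-yl]-2-methylcyclohex-1-en-1-yl}oxy)silane
Product: 11 (2R,5S)-2-bromo-5-[(2S,5R)-5-bromo-2,6,6-trimethyloxan-2-yl]-2-methylcyclohexan-1-one
Conditions: NBS (1.05 equiv), THF, −78 °C
Reagents that add atoms: N-bromosuccinimide, O=C1CCC(=O)N1Br
Why: Electrophilic α-bromination of a silyl enol ether, in which the half-chair with the bulky oxanyl group equatorial should be attacked along the axial trajectory (chair-like transition state), placing bromine axial and cis to the oxanyl group (2R) as required for C-4 of the target.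

Step 6
Reactants: 11 (2R,5S)-2-bromo-5-[(2S,5R)-5-bromo-2,6,6-trimethyloxan-2-yl]-2-methylcyclohexan-1-one
Product: 12 (1S,2R,5S)-2-bromo-5-[(2S,5R)-5-bromo-2,6,6-trimethyloxan-2-yl]-2-methylcyclohexan-1-ol
Conditions: NaBH4, CeCl3·7H2O, MeOH, −40 °C
Reagents that add atoms: none
Why: Luche-type borohydride reduction, in which hydride should add along the axial trajectory anti to the axial C–Br bond (Felkin–Anh polar control, reinforced by bromine shielding the other face) to give the equatorial (1S) alcohol cis to bromine, the low temperature and weakly basic medium suppressing loss of HBr.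

Step 7
Reactants: 12 (1S,2R,5S)-2-bromo-5-[(2S,5R)-5-bromo-2,6,6-trimethyloxan-2-yl]-2-methylcyclohexan-1-ol
Product: 14 (2S,5R)-5-bromo-2-[(1S,3R,4R)-4-bromo-3-chloro-4-methylcyclohexyl]-2,6,6-trimethyloxane, via triflate 13 (not isolated)
Conditions: Tf2O, 2,6-lutidine, CH2Cl2, −40 °C; then n-Bu4NCl, 0 °C to rt
Reagents that add atoms: tetrabutylammonium chloride, CCCC[N+](CCCC)(CCCC)CCCC.[Cl-]
Why: Triflate formation followed by bimolecular displacement with chloride (the inversion used for equatorial sugar triflates), in which the equatorial triflate has neither an anti-periplanar bromine to assist ionisation nor an anti-periplanar hydrogen for elimination, so chloride should enter along the axial direction with inversion to give the axial (3R) chloride trans-diaxial to bromine.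

## Compound list

1 | (S)-(+)-linalool, (3S)-3,7-dimethylocta-1,6-dien-3-ol | CC(C)=CCC[C@](C)(O)C=C | starting material
2 | (3R,6S)-3-bromo-6-ethenyl-2,2,6-trimethyloxane | CC1(C)O[C@](C)(C=C)CC[C@H]1Br | intermediate
3 | (E)-but-2-enal (crotonaldehyde) | C/C=C/C=O | starting material
4 | (E)-3-[(2S,5R)-5-bromo-2,6,6-trimethyloxan-2-yl]prop-2-enal | CC1(C)O[C@](C)(/C=C/C=O)CC[C@H]1Br | intermediate
5 | tert-butyl 3-oxopentanoate | CCC(=O)CC(=O)OC(C)(C)C | starting material
6 | tert-butyl (3S)-3-[(2S,5R)-5-bromo-2,6,6-trimethyloxan-2-yl]-5-oxo-2-propanoylpentanoate (C-2 epimers; Michael adduct) | CC1(C)O[C@](C)([C@@H](CC=O)C(C(=O)CC)C(=O)OC(C)(C)C)CC[C@H]1Br | intermediate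
7 | tert-butyl (6S)-6-[(2S,5R)-5-bromo-2,6,6-trimethyloxan-2-yl]-3-methyl-2-oxocyclohex-3-ene-1-carboxylate (C-1 epimers) | CC1(C)O[C@](C)([C@H]2CC=C(C)C(=O)C2C(=O)OC(C)(C)C)CC[C@H]1Br | intermediate
8 | (6S)-6-[(2S,5R)-5-bromo-2,6,6-trimethyloxan-2-yl]-3-methyl-2-oxocyclohex-3-ene-1-carboxylic acid (C-1 epimers) | CC1(C)O[C@](C)([C@H]2CC=C(C)C(=O)C2C(=O)O)CC[C@H]1Br | intermediate
9 | (5S)-5-[(2S,5R)-5-bromo-2,6,6-trimethyloxan-2-yl]-2-methylcyclohex-2-en-1-one | CC1(C)O[C@](C)([C@H]2CC=C(C)C(=O)C2)CC[C@H]1Br | intermediate
10 | triethyl({(5S)-5-[(2S,5R)-5-bromo-2,6,6-trimethyloxan-2-yl]-2-methylcyclohex-1-en-1-yl}oxy)silane | CC1(C)O[C@](C)([C@H]2CCC(C)=C(O[Si](CC)(CC)CC)C2)CC[C@H]1Br | intermediate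
11 | (2R,5S)-2-bromo-5-[(2S,5R)-5-bromo-2,6,6-trimethyloxan-2-yl]-2-methylcyclohexan-1-one | CC1(C)O[C@](C)([C@H]2CC[C@@](C)(Br)C(=O)C2)CC[C@H]1Br | intermediate
12 | (1S,2R,5S)-2-bromo-5-[(2S,5R)-5-bromo-2,6,6-trimethyloxan-2-yl]-2-methylcyclohexan-1-ol | CC1(C)O[C@](C)([C@H]2CC[C@@](C)(Br)[C@@H](O)C2)CC[C@H]1Br | intermediate
13 | (1S,2R,5S)-2-bromo-5-[(2S,5R)-5-bromo-2,6,6-trimethyloxan-2-yl]-2-methylcyclohexyl trifluoromethanesulfonate | CC1(C)O[C@](C)([C@H]2CC[C@@](C)(Br)[C@@H](OS(=O)(=O)C(F)(F)F)C2)CC[C@H]1Br | intermediate
14 | (2S,5R)-5-bromo-2-[(1S,3R,4R)-4-bromo-3-chloro-4-methylcyclohexyl]-2,6,6-trimethyloxane | CC1(C)O[C@](C)([C@H]2CC[C@@](C)(Br)[C@H](Cl)C2)CC[C@H]1Br | target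

## Step count and risks

Total step count: 7. Longest linear sequence: 7 steps (from 1).

Steps most likely to fail:

Step 3. The conjugate addition may stall because both iminium formation and attack at the β-carbon are slowed by the adjacent fully substituted oxane carbon, or facial selectivity may erode if the substrate's own bias opposes the catalyst. The fallback replaces amine catalysis by a stoichiometric, auxiliary-controlled aza-enolate addition; it sets out from 2 and returns to the route at 9. Cross-metathesis of 2 with methyl acrylate under the conditions of step 2 should give methyl (E)-3-[(2S,5R)-5-bromo-2,6,6-trimethyloxan-2-yl]prop-2-enoate F1. Butan-2-one is condensed with (S)-1-amino-2-(methoxymethyl)pyrrolidine to the hydrazone (2S)-N-(butan-2-ylidene)-2-(methoxymethyl)pyrrolidin-1-amine F2, which is lithiated at its methyl group (LiN(i-Pr)2, THF, −78 °C) and added to F1 in an Enders-type asymmetric Michael addition to give methyl (3R)-3-[(2S,5R)-5-bromo-2,6,6-trimethyloxan-2-yl]-5-{[(2S)-2-(methoxymethyl)pyrrolidin-1-yl]imino}heptanoate F3. The sense of induction of the auxiliary is not certain here; the enantiomeric auxiliary would be used if it proved opposite. i-Bu2AlH (CH2Cl2, −78 °C) should reduce the ester, with the ketone still masked, to (3R)-3-[(2S,5R)-5-bromo-2,6,6-trimethyloxan-2-yl]-5-{[(2S)-2-(methoxymethyl)pyrrolidin-1-yl]imino}heptanal F4. Aqueous oxalic acid then frees (3S)-3-[(2S,5R)-5-bromo-2,6,6-trimethyloxan-2-yl]-5-oxoheptanal F5, and TsOH in toluene at 80 °C closes it by aldol condensation to 9.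

Step 7. Substitution at the secondary carbon next to the fully substituted C–Br carbon may be slow, so that elimination or loss of HBr competes. The fallback introduces both halogens together by anti addition instead of substitution; it sets out from 9 and returns at 14. Condensation of 9 with TsNHNH2 (EtOH, rt) should give N'-[(5S)-5-[(2S,5R)-5-bromo-2,6,6-trimethyloxan-2-yl]-2-methylcyclohex-2-en-1-ylidene]-4-methylbenzenesulfonohydrazide F6. Catecholborane (CHCl3, 0 °C) followed by NaOAc·3H2O at reflux should reduce it with 1,3-transposition of the double bond to (2S,5R)-5-bromo-2,6,6-trimethyl-2-[(1S)-4-methylcyclohex-3-en-1-yl]oxane F7. Bu4N[BrCl2] (CH2Cl2, −78 °C) then adds bromine chloride anti. The bromonium ion on the face cis to the oxanyl group is opened trans-diaxially by chloride at the secondary carbon to give 14. The other bromonium face leads to the regioisomeric diaxial adduct, which is Markovnikov-favoured and may predominate; it would have to be separated by chromatography.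

Step 2. Metathesis at a vinyl group on a fully substituted carbon may be sluggish, and the catalyst may decompose in the presence of the enal before conversion is complete. The fallback replaces metathesis by oxidative cleavage and olefination; it sets out from 2 and returns at 4. Ozonolysis (O3, CH2Cl2/MeOH, −78 °C; then Me2S) should give (2S,5R)-5-bromo-2,6,6-trimethyloxane-2-carbaldehyde F8, and Wittig olefination with Ph3P=CHCHO (toluene, 80 °C) should give the (E)-enal 4.

## Further compounds

F1 | step 3 | methyl (E)-3-[(2S,5R)-5-bromo-2,6,6-trimethyloxan-2-yl]prop-2-enoate | CC1(C)O[C@](C)(/C=C/C(=O)OC)CC[C@H]1Br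
F2 | step 3 | (2S)-N-(butan-2-ylidene)-2-(methoxymethyl)pyrrolidin-1-amine | CCC(C)=NN1CCC[C@H]1COC
F3 | step 3 | methyl (3R)-3-[(2S,5R)-5-bromo-2,6,6-trimethyloxan-2-yl]-5-{[(2S)-2-(methoxymethyl)pyrrolidin-1-yl]imino}heptanoate | CC1(C)O[C@](C)([C@@H](CC(=O)OC)CC(CC)=NN2CCC[C@H]2COC)CC[C@H]1Br
F4 | step 3 | (3R)-3-[(2S,5R)-5-bromo-2,6,6-trimethyloxan-2-yl]-5-{[(2S)-2-(methoxymethyl)pyrrolidin-1-yl]imino}heptanal | CC1(C)O[C@](C)([C@@H](CC=O)CC(CC)=NN2CCC[C@H]2COC)CC[C@H]1Br
F5 | step 3 | (3S)-3-[(2S,5R)-5-bromo-2,6,6-trimethyloxan-2-yl]-5-oxoheptanal | CC1(C)O[C@](C)([C@@H](CC=O)CC(=O)CC)CC[C@H]1Br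
F6 | step 7 | N'-[(5S)-5-[(2S,5R)-5-bromo-2,6,6-trimethyloxan-2-yl]-2-methylcyclohex-2-en-1-ylidene]-4-methylbenzenesulfonohydrazide | CC1(C)O[C@](C)([C@H]2CC=C(C)C(=NNS(=O)(=O)c3ccc(C)cc3)C2)CC[C@H]1Br
F7 | step 7 | (2S,5R)-5-bromo-2,6,6-trimethyl-2-[(1S)-4-methylcyclohex-3-en-1-yl]oxane | CC1(C)O[C@](C)([C@H]2CCC(C)=CC2)CC[C@H]1Br
F8 | step 2 | (2S,5R)-5-bromo-2,6,6-trimethyloxane-2-carbaldehyde | CC1(C)O[C@](C)(C=O)CC[C@H]1Br
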